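**Retrosynthetic overview**

1. The C15 ester is cut first (Mitsunobu with p-coumaric acid), then C4–C15 (Stille hydroxymethylation of a C4 alkenyl iodide), then C7–C11 (acrylate grown on a C7 ketone through a Knoevenagel adduct).
2. Ring B is opened at C5–C6 and C8–C9: carbons C6–C7–C8 come from 2-methoxypropene, joined to a monocyclic ring A allylic alcohol in one flask by O-vinylation, [3,3] shift and aldol condensation.
3. Enabling feature: in ring A the C3 carbinol is allylic to C4=C5, and the formyl carbon C9 sits on quaternary C10, 1,3 to C5. The shift from O3 to C5 therefore transfers the C3 configuration to C5 (trans ring fusion), leaves the double bond at C3=C4 as in the target, and places the new acetonyl methyl (C8) within reach of C9.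
4. Ring order: ring A first (enantioselective Diels–Alder, sets C10), then ring B (key step); C3 is set by CBS reduction, C7 by axial hydride addition.

Key step: step 5

Remark on locants: eudesmane numbering is used (C10 methyl-bearing fusion carbon, C5 the CH fusion carbon, C4 bears C15, C7 bears C11 with ester carbon C12 and methylene C13); β is the face of the C10 methyl group.

Assumption: the (1S,2S)-salen chromium catalyst is taken to give (S)-4; if the sense of induction is the opposite, the (1R,2R) catalyst is used instead.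

**Route**

Step 1
Reactants: 1 (E)-3-[(tert-butyldimethylsilyl)oxy]-N,N-dimethylbuta-1,3-dien-1-amine; 2 methacrolein
Product: 4 (S)-1-methyl-4-oxocyclohex-2-ene-1-carbaldehyde, via cycloadduct 3 (not isolated)
Conditions: (salen)CrCl/AgSbF6 (5 mol % each; salen = (1S,2S)-N,N′-bis(3,5-di-tert-butylsalicylidene)cyclohexane-1,2-diamine dianion), 4 Å MS, CH2Cl2, −40 °C; then 1 M HCl, THF, 0 °C
Reagents that add atoms: none
Why: Catalytic enantioselective Diels–Alder reaction of a 1-amino-3-siloxy diene with an α-substituted acrolein bound to the cationic trivalent chromium salen Lewis acid, in which the amino terminus bonds to the α-carbon so that the quaternary stereocenter C10 (methyl and formyl carbon C9) is set by the catalyst through the endo transition state, after which acid hydrolyses the silyl enol ether and eliminates dimethylamine to the enone.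

Step 2
Reactants: 4 (S)-1-methyl-4-oxocyclohex-2-ene-1-carbaldehyde
Product: 5 (S)-4-(dimethoxymethyl)-4-methylcyclohex-2-en-1-one
Conditions: HC(OMe)3, CeCl3·7H2O (10 mol %), MeOH, 0 °C to rt
Reagents that add atoms: trimethyl orthoformate (COC(OC)OC)
Why: Chemoselective acetalisation, since the aldehyde is far more electrophilic than the conjugated ketone, which masks C9 against borane in step 4 and against vinylogous deformylation.

Step 3
Reactants: 5 (S)-4-(dimethoxymethyl)-4-methylcyclohex-2-en-1-one
Product: 6 (S)-4-(dimethoxymethyl)-2-iodo-4-methylcyclohex-2-en-1-one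
Conditions: I2, pyridine, CH2Cl2, 0 °C to rt
Reagents that add atoms: iodine (II)
Why: α-Iodination of a cyclic enone by the pyridine conjugate addition, enolate iodination and elimination sequence, which places at C4 the iodide that sharpens the next reduction and later anchors C15.

Step 4
Reactants: 6 (S)-4-(dimethoxymethyl)-2-iodo-4-methylcyclohex-2-en-1-one
Product: 7 (1S,4S)-4-(dimethoxymethyl)-2-iodo-4-methylcyclohex-2-en-1-ol
Conditions: (R)-Me-CBS oxazaborolidine ((R)-1-methyl-3,3-diphenyltetrahydro-1H,3H-pyrrolo[1,2-c][1,3,2]oxazaborole, 20 mol %), BH3·SMe2, THF, −20 °C; MeOH quench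
Reagents that add atoms: none
Why: CBS reduction in which the 2-iodovinyl carbon acts as the large group, so the (R)-catalyst should give the (1S)-carbinol with the hydroxyl cis to the C10 methyl group (reagent control, in the sense that turns acetophenone into (S)-1-phenylethanol), the minor enantiomer of 6 ending as a separable diastereomer.

Step 5
Reactants: 7 (1S,4S)-4-(dimethoxymethyl)-2-iodo-4-methylcyclohex-2-en-1-ol; 8 2-methoxypropene
Product: 12 (4aR,8aR)-8-iodo-4a-methyl-4a,5,6,8a-tetrahydronaphthalen-2(1H)-one, via allyl isopropenyl ether 9 (not isolated), via methyl ketone 10 (not isolated), via keto aldehyde 11 (not isolated)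
Conditions: 2-methoxypropene (10 equiv), PPTS (5 mol %), xylene, 140 °C, sealed tube; volatiles removed; then TsOH·H2O (20 mol %), wet toluene, 90 °C
Reagents that add atoms: none
Why: Acid-catalysed exchange turns the C3 hydroxyl into isopropenyl ether 9, whose [3,3]-sigmatropic shift (ketal Claisen rearrangement, Saucy–Marbet variant) forms C5–C6 and gives methyl ketone 10; aqueous acid then frees the C9 aldehyde (11) and the methyl ketone closes onto it by intramolecular aldol condensation, forming C8–C9 as the C8=C9 bond of enone 12. The closest known reaction types are the ketal Claisen rearrangement of cyclohex-2-enols, 2-halo-substituted ones included, and the cyclisation of 2,2-disubstituted 5-oxohexanals to 4,4-disubstituted cyclohexenones. Ring B is closed in the aldol step in the 6-(enolexo)-exo-trig mode, whereas the [3,3] step closes no ring but uses the temporary O3–C7 bond, which is absent from the target and is broken in the same event. The new stereocenter C5 is controlled by C3, because the shift is suprafacial and exchanges the β C3–O bond for a β C5–C6 bond, cis to the C10 methyl group and trans to C9, which fixes the trans ring fusion at a carbon that cannot epimerise afterwards. The step needs site selectivity in the aldol, which the substrate secures because only enolisation towards C8 can give a six-membered ring and the C9 aldehyde has no α-hydrogen, and it needs the allylic ether to survive, which the electron-withdrawing iodine at C4 and the weak acid of the first stage favour.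

Step 6
Reactants: 12 (4aR,8aR)-8-iodo-4a-methyl-4a,5,6,8a-tetrahydronaphthalen-2(1H)-one
Product: 13 (4aR,8aR)-8-iodo-4a-methyl-3,4,4a,5,6,8a-hexahydronaphthalen-2(1H)-one
Conditions: [(Ph3P)CuH]6 (0.35 equiv), H2O (5 equiv), benzene, rt
Reagents that add atoms: none
Why: Conjugate reduction of an enone by a phosphine-stabilised copper hydride, chemoselective for the C8=C9 enone bond and expected to leave the trisubstituted alkenyl iodide untouched, whereas catalytic hydrogenation would cleave the C–I bond.

Step 7
Reactants: 13 (4aR,8aR)-8-iodo-4a-methyl-3,4,4a,5,6,8a-hexahydronaphthalen-2(1H)-one; 14 2,2-dimethyl-1,3-dioxane-4,6-dione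
Product: 15 5-[(4aR,8aR)-8-iodo-4a-methyl-3,4,4a,5,6,8a-hexahydronaphthalen-2(1H)-ylidene]-2,2-dimethyl-1,3-dioxane-4,6-dione
Conditions: TiCl4, pyridine, THF, 0 °C to rt
Reagents that add atoms: none
Why: Knoevenagel condensation of an unhindered cyclohexanone with a cyclic malonate under titanium tetrachloride/pyridine activation, which attaches C11 together with both candidate carbonyl carbons to C7.

Step 8
Reactants: 15 5-[(4aR,8aR)-8-iodo-4a-methyl-3,4,4a,5,6,8a-hexahydronaphthalen-2(1H)-ylidene]-2,2-dimethyl-1,3-dioxane-4,6-dione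
Product: 16 5-[(2R,4aS,8aR)-8-iodo-4a-methyl-1,2,3,4,4a,5,6,8a-octahydronaphthalen-2-yl]-2,2-dimethyl-1,3-dioxane-4,6-dione
Conditions: NaBH4, MeOH/CH2Cl2, −40 to 0 °C; 1 M HCl work-up
Reagents that add atoms: none
Why: Conjugate hydride reduction of an alkylidene malonate, in which the small hydride should add to C7 along the axial trajectory (α face, as in borohydride additions to cyclohexanones and cyclohexylidene malonates), making the new C7–H bond axial (α) and the C11 substituent equatorial (β).

Step 9
Reactants: 16 5-[(2R,4aS,8aR)-8-iodo-4a-methyl-1,2,3,4,4a,5,6,8a-octahydronaphthalen-2-yl]-2,2-dimethyl-1,3-dioxane-4,6-dione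
Product: 18 methyl 2-[(2R,4aS,8aR)-8-iodo-4a-methyl-1,2,3,4,4a,5,6,8a-octahydronaphthalen-2-yl]prop-2-enoate, via Mannich base 17 (not isolated)
Conditions: dimethyl(methylidene)ammonium iodide (2.5 equiv), MeOH, 65 °C
Reagents that add atoms: dimethyl(methylidene)ammonium iodide (C[N+](C)=C.[I-]); methanol (CO)
Why: Mannich reaction at the acidic C11–H followed by methanolysis of the dioxanedione, decarboxylation and β-elimination of dimethylamine, the established one-flask conversion of 5-monoalkyl 2,2-dimethyl-1,3-dioxane-4,6-diones into methyl 2-alkylacrylates, which creates the C13 methylene and the C12 methyl ester without touching C7.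

Step 10
Reactants: 18 methyl 2-[(2R,4aS,8aR)-8-iodo-4a-methyl-1,2,3,4,4a,5,6,8a-octahydronaphthalen-2-yl]prop-2-enoate
Product: 19 methyl 2-[(2R,4aR,8aR)-8-(hydroxymethyl)-4a-methyl-1,2,3,4,4a,5,6,8a-octahydronaphthalen-2-yl]prop-2-enoate
Conditions: Bu3SnCH2OH (1.5 equiv), Pd(PPh3)4 (10 mol %), dioxane, 95 °C
Reagents that add atoms: (tributylstannyl)methanol (CCCC[Sn](CCCC)(CCCC)CO)
Why: Stille cross-coupling of the alkenyl iodide with a hydroxymethylstannane (oxidative addition to zerovalent palladium, transmetalation, reductive elimination), which installs C15 as the free allylic alcohol on C4 with the C3=C4 geometry fixed by the ring.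

Step 11
Reactants: 19 methyl 2-[(2R,4aR,8aR)-8-(hydroxymethyl)-4a-methyl-1,2,3,4,4a,5,6,8a-octahydronaphthalen-2-yl]prop-2-enoate; 20 (E)-3-(4-hydroxyphenyl)prop-2-enoic acid
Product: 21 methyl 2-[(2R,4aR,8aR)-8-({[(2E)-3-(4-hydroxyphenyl)prop-2-enoyl]oxy}methyl)-4a-methyl-1,2,3,4,4a,5,6,8a-octahydronaphthalen-2-yl]prop-2-enoate
Conditions: PPh3, diisopropyl azodicarboxylate (DIAD), THF, 0 °C to rt
Reagents that add atoms: none
Why: Mitsunobu esterification, in which the primary allylic alcohol is activated as its oxyphosphonium salt and displaced by the carboxylate, the carboxylic acid (pKa about 4.5) being deprotonated in preference to the phenol (pKa about 10), so the phenol should not need protection.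

**Compound list**

1 | (E)-3-[(tert-butyldimethylsilyl)oxy]-N,N-dimethylbuta-1,3-dien-1-amine | CN(C)/C=C/C(=C)O[Si](C)(C)C(C)(C)C | starting material
2 | methacrolein (2-methylprop-2-enal) | CC(=C)C=O | starting material
3 | cycloadduct, (1S,2R)-4-[(tert-butyldimethylsilyl)oxy]-2-(dimethylamino)-1-methylcyclohex-3-ene-1-carbaldehyde | O=C[C@@]1(C)CCC(O[Si](C)(C)C(C)(C)C)=C[C@H]1N(C)C | intermediate
4 | (S)-1-methyl-4-oxocyclohex-2-ene-1-carbaldehyde | O=C[C@@]1(C)CCC(=O)C=C1 | intermediate
5 | (S)-4-(dimethoxymethyl)-4-methylcyclohex-2-en-1-one | COC(OC)[C@@]1(C)CCC(=O)C=C1 | intermediate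
6 | (S)-4-(dimethoxymethyl)-2-iodo-4-methylcyclohex-2-en-1-one | COC(OC)[C@@]1(C)CCC(=O)C(I)=C1 | intermediate
7 | (1S,4S)-4-(dimethoxymethyl)-2-iodo-4-methylcyclohex-2-en-1-ol | COC(OC)[C@@]1(C)CC[C@H](O)C(I)=C1 | intermediate
8 | 2-methoxypropene | COC(C)=C | starting material
9 | allyl isopropenyl ether, (3S,6S)-3-(dimethoxymethyl)-1-iodo-3-methyl-6-(prop-1-en-2-yloxy)cyclohex-1-ene | COC(OC)[C@@]1(C)CC[C@H](OC(C)=C)C(I)=C1 | intermediate
10 | methyl ketone, 1-[(1R,6S)-6-(dimethoxymethyl)-2-iodo-6-methylcyclohex-2-en-1-yl]propan-2-one | COC(OC)[C@@]1(C)CCC=C(I)[C@@H]1CC(C)=O | intermediate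
11 | keto aldehyde, (1S,2R)-3-iodo-1-methyl-2-(2-oxopropyl)cyclohex-3-ene-1-carbaldehyde | O=C[C@@]1(C)CCC=C(I)[C@@H]1CC(C)=O | intermediate
12 | (4aR,8aR)-8-iodo-4a-methyl-4a,5,6,8a-tetrahydronaphthalen-2(1H)-one | O=C1C=C[C@@]2(C)CCC=C(I)[C@@H]2C1 | intermediate
13 | (4aR,8aR)-8-iodo-4a-methyl-3,4,4a,5,6,8a-hexahydronaphthalen-2(1H)-one | O=C1CC[C@@]2(C)CCC=C(I)[C@@H]2C1 | intermediate
14 | 2,2-dimethyl-1,3-dioxane-4,6-dione | CC1(C)OC(=O)CC(=O)O1 | starting material
15 | 5-[(4aR,8aR)-8-iodo-4a-methyl-3,4,4a,5,6,8a-hexahydronaphthalen-2(1H)-ylidene]-2,2-dimethyl-1,3-dioxane-4,6-dione | O=C1OC(C)(C)OC(=O)C1=C3CC[C@@]2(C)CCC=C(I)[C@@H]2C3 | intermediate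
16 | 5-[(2R,4aS,8aR)-8-iodo-4a-methyl-1,2,3,4,4a,5,6,8a-octahydronaphthalen-2-yl]-2,2-dimethyl-1,3-dioxane-4,6-dione | O=C1OC(C)(C)OC(=O)C1[C@@H]3CC[C@@]2(C)CCC=C(I)[C@@H]2C3 | intermediate
17 | Mannich base, 5-[(dimethylamino)methyl]-5-[(2R,4aS,8aR)-8-iodo-4a-methyl-1,2,3,4,4a,5,6,8a-octahydronaphthalen-2-yl]-2,2-dimethyl-1,3-dioxane-4,6-dione | CN(C)CC1(C(=O)OC(C)(C)OC1=O)[C@@H]3CC[C@@]2(C)CCC=C(I)[C@@H]2C3 | intermediate
18 | methyl 2-[(2R,4aS,8aR)-8-iodo-4a-methyl-1,2,3,4,4a,5,6,8a-octahydronaphthalen-2-yl]prop-2-enoate | C=C(C(=O)OC)[C@@H]1CC[C@@]2(C)CCC=C(I)[C@@H]2C1 | intermediate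
19 | methyl 2-[(2R,4aR,8aR)-8-(hydroxymethyl)-4a-methyl-1,2,3,4,4a,5,6,8a-octahydronaphthalen-2-yl]prop-2-enoate | C=C(C(=O)OC)[C@@H]1CC[C@@]2(C)CCC=C(CO)[C@@H]2C1 | intermediate
20 | (E)-3-(4-hydroxyphenyl)prop-2-enoic acid (p-coumaric acid) | OC(=O)/C=C/c1ccc(O)cc1 | starting material
21 | methyl 2-[(2R,4aR,8aR)-8-({[(2E)-3-(4-hydroxyphenyl)prop-2-enoyl]oxy}methyl)-4a-methyl-1,2,3,4,4a,5,6,8a-octahydronaphthalen-2-yl]prop-2-enoate | C=C(C(=O)OC)[C@@H]1CC[C@@]2(C)CCC=C(COC(=O)/C=C/c3ccc(O)cc3)[C@@H]2C1 | target

**Step count and risks**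

Total steps: 11. Longest linear sequence: 11 steps (from 1 and 2 to 21; the route is fully linear).

Steps most likely to fail:

1. Step 5. The isopropenyl ether may ionise at C3 under acid and heat and eliminate to a diene before it rearranges, or the telescoped aldol closure may stall at the open keto aldehyde. Fallback: from 7, an Eschenmoser–Claisen rearrangement (N,N-dimethylacetamide dimethyl acetal, xylene, 140 °C, no acid) transfers an acetamide unit to C5 with the same C3-to-C5 chirality transfer and should give 2-[(1R,6S)-6-(dimethoxymethyl)-2-iodo-6-methylcyclohex-2-en-1-yl]-N,N-dimethylacetamide F1. Addition of MeLi/CeCl3 (THF, −78 °C) to the amide gives the methyl ketone, which is 10, now isolated. The route is rejoined at 10, which is hydrolysed and cyclised in a separate operation (1 M HCl/THF, then KOH/MeOH) to 12.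

2. Step 8. Poor facial selectivity of hydride addition at C7 would give the axial (7α) side chain, which cannot be corrected later. Fallback: from 12, 1,2-reduction with LiBH(s-Bu)3 (THF, −78 °C) from the equatorial direction should give the axial allylic alcohol (2R,4aR,8aR)-8-iodo-4a-methyl-1,2,4a,5,6,8a-hexahydronaphthalen-2-ol F2. Mitsunobu C-alkylation of 14 with F2 (PPh3, DIAD, THF) displaces the activated 7α oxygen with inversion at C7 (C9 is neopentyl, so allylic transposition is disfavoured) and should give 5-[(2S,4aR,8aR)-8-iodo-4a-methyl-1,2,4a,5,6,8a-hexahydronaphthalen-2-yl]-2,2-dimethyl-1,3-dioxane-4,6-dione F3 with the side chain 7β. Diimide (2-nitrobenzenesulfonyl hydrazide, Et3N, CH2Cl2) then saturates only the disubstituted C8=C9 bond and gives 16, where the route is rejoined; steps 6 to 8 are bypassed.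

3. Step 10. Transmetalation of the hydroxymethylstannane at the hindered C4 position may be slow, so that the iodide is lost by reduction or by Heck-type reaction with the acrylate. Fallback: from 18, palladium-catalysed formylation (CO 1 atm, HCO2Na, PdCl2(PPh3)2, DMF, 90 °C) should give the enal methyl 2-[(2R,4aR,8aR)-8-formyl-4a-methyl-1,2,3,4,4a,5,6,8a-octahydronaphthalen-2-yl]prop-2-enoate F4. Luche 1,2-reduction (NaBH4, CeCl3·7H2O, MeOH, −78 °C) of the aldehyde then gives 19.

**Further compounds**

F1 | step 5 | 2-[(1R,6S)-6-(dimethoxymethyl)-2-iodo-6-methylcyclohex-2-en-1-yl]-N,N-dimethylacetamide | COC(OC)[C@@]1(C)CCC=C(I)[C@@H]1CC(=O)N(C)C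
F2 | step 8 | (2R,4aR,8aR)-8-iodo-4a-methyl-1,2,4a,5,6,8a-hexahydronaphthalen-2-ol | O[C@H]1C=C[C@@]2(C)CCC=C(I)[C@@H]2C1
F3 | step 8 | 5-[(2S,4aR,8aR)-8-iodo-4a-methyl-1,2,4a,5,6,8a-hexahydronaphthalen-2-yl]-2,2-dimethyl-1,3-dioxane-4,6-dione | O=C1OC(C)(C)OC(=O)C1[C@@H]3C=C[C@@]2(C)CCC=C(I)[C@@H]2C3
F4 | step 10 | methyl 2-[(2R,4aR,8aR)-8-formyl-4a-methyl-1,2,3,4,4a,5,6,8a-octahydronaphthalen-2-yl]prop-2-enoate | C=C(C(=O)OC)[C@@H]1CC[C@@]2(C)CCC=C(C=O)[C@@H]2C1
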